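The C8 methyl group, ring B and the C4 gem-dimethyl carbon together form the p-menthane skeleton of (R)-carvone, whose C5 stereocentre steers all the others. The synthesis rests on stitching a two-carbon C2–C3 linchpin between the two neopentyl arms of ring A: C4 on C5 and C1 on quaternary C10. In one flask, diethylphosphonoacetic acid is joined through its acyl carbon to the tertiary C4 radical (nickel catalysis) and through its phosphonate carbon to the C1 aldehyde. This closes ring A as a Δ1-en-3-one. The precursor is a monocyclic bromo keto aldehyde. The step exploits the C3 oxygen next to quaternary C4 and the trans C1/C4 arms that preset the ring fusion.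

Key step: step 5

Remark: C-numbers follow labdane numbering of the target (ring A: C1–C5 and C10; ring B: C5–C10; side chain C11–C16). p-Toluenesulfonyl bromide and 3-bromofuran-2(5H)-one are taken as catalogue chemicals.

Step 1
Reactants: 1 (R)-(−)-carvone
Product: 2 (5R,6S)-2,6-dimethyl-5-(prop-1-en-2-yl)cyclohex-2-en-1-one (6-methylcarvone; trans epimer shown; the C6 epimer is carried along)
Conditions: LDA, THF, −78 °C; MeI, −78 → 0 °C
Reagents that add atoms: iodomethane, CI
Why: Kinetic α′-deprotonation gives the cross-conjugated lithium dienolate, and its enolate alkylation (SN2) by MeI occurs mainly anti to the C5 isopropenyl group; the new centre is planarised again in step 2, so its configuration does not matter.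

Step 2
Reactants: 2 6-methylcarvone
Product: 3 (5S,6R)-6-(hydroxymethyl)-2,6-dimethyl-5-(prop-1-en-2-yl)cyclohex-2-en-1-one (CH2OH trans and CH3 cis to isopropenyl)
Conditions: LDA, THF, −78 °C; CH2O (gas from cracked paraformaldehyde), −78 °C; AcOH quench at −78 °C
Reagents that add atoms: formaldehyde, C=O
Why: In this aldol-type hydroxymethylation of the tetrasubstituted lithium enolate, formaldehyde approaches the face opposite the neighbouring C5 isopropenyl group, which places C1 trans to C4 and the methyl group cis to it and so sets quaternary C10.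

Step 3
Reactants: 3 hydroxymethyl enone
Product: 4 (1R,6S)-1,3-dimethyl-2-oxo-6-(prop-1-en-2-yl)cyclohex-3-ene-1-carbaldehyde
Conditions: DMP (1,1,1-triacetoxy-1,1-dihydro-1,2-benziodoxol-3(1H)-one), NaHCO3, CH2Cl2, 0 → 23 °C
Reagents that add atoms: none
Why: Hypervalent-iodine oxidation of the neopentyl primary alcohol runs under neutral conditions, so the retro-aldol-prone β-hydroxy ketone and both alkenes stay intact and no stereocentre is touched.

Step 4
Reactants: 4 keto aldehyde
Product: 5 (1R,6R)-6-(2-bromopropan-2-yl)-1,3-dimethyl-2-oxocyclohex-3-ene-1-carbaldehyde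
Conditions: Co(acac)2 (25 mol%), t-BuOOH (25 mol%), Et3SiH, TsBr, n-PrOH, 23 °C
Reagents that add atoms: p-toluenesulfonyl bromide, Cc1ccc(cc1)S(=O)(=O)Br
Why: Cobalt-hydride hydrogen-atom transfer (Markovnikov radical hydrobromination) picks the electron-rich 1,1-disubstituted alkene over the enone, and the tertiary C4 radical abstracts bromine from TsBr, so no C4 cation arises that the C1 carbonyl oxygen could trap.

Step 5
Reactants: 5 bromo keto aldehyde; 6 diethylphosphonoacetic acid
Product: 8 trans-octalin dienedione (4,4,8,10-tetramethyl-Δ1,Δ7-3,9-dione; 5α-H; 10β-CH3), via β-keto phosphonate 7 (not isolated)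
Conditions: 6 (1.5 equiv), Boc2O, Ni(acac)2 (10 mol%), 4,4′-di-tert-butyl-2,2′-bipyridine, Zn, MgCl2, MeCN/THF, 25 °C; then LiCl, DBU, 25 °C (same flask)
Reagents that add atoms: none
Why: Boc2O converts 6 into its mixed anhydride, which adds oxidatively to zerovalent nickel; the acylnickel species captures the tertiary C4 radical released from 5 by bromine abstraction, and reductive elimination forges C3–C4 while Zn turns the catalyst over, which is the known reductive acyl cross-electrophile coupling of unactivated tertiary alkyl bromides with activated alkyl carboxylic acids. LiCl/DBU then deprotonates 7 at C2, and the chelated phosphonate carbanion adds to the C1 aldehyde and expels diethyl phosphate in an intramolecular Horner–Wadsworth–Emmons reaction that forms C1=C2. Ring A closes in the 6-(enolexo)-exo-trig mode, and the six-membered ring allows only the cis-alkene. No stereocentre is created: C5 and C10 are already in place, and their trans-diequatorial C4 and C1 arms translate directly into the trans ring fusion. The step needs C4 to react as a radical and not as a cation, which the C1 carbonyl oxygen would trap in a five-membered ring, and it needs acylation to precede olefination; single-electron activation by nickel secures the first point and the late addition of base the second. The ring-B enone survives because intramolecular attack of the C4 radical would give a four-membered ring and the trisubstituted, α-methylated acceptor is slow in intermolecular addition.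

Step 6
Reactants: 8 dienedione
Product: 10 trans-decalin-3,9-dione (4,4,8,10-tetramethyl; 5α-H; 8α-CH3; 10β-CH3), via C8-epimeric diketone mixture 9 (not isolated)
Conditions: H2 (1 atm), Pd/C, EtOAc, 23 °C; filter; NaOMe (0.2 equiv), MeOH, 23 °C
Reagents that add atoms: none
Why: Heterogeneous catalytic hydrogenation saturates both enone C=C bonds and leaves the ketones, and base-mediated enolisation of the C9 ketone then equilibrates C8 to the equatorial 8α-methyl epimer, which avoids the syn-diaxial clash with the 10β-methyl group.

Step 7
Reactants: 10 diketone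
Product: 11 3β-hydroxy-4,4,8α,10β-tetramethyl-trans-decalin-9-one
Conditions: NaBH4 (0.5 equiv), MeOH/CH2Cl2, −40 °C
Reagents that add atoms: none
Why: The borohydride reduction is chemoselective because the C9 ketone is shielded by quaternary C10 and the C8 methyl, and hydride reaches C3 axially from the α face, opposite the axial 4β- and 10β-methyl groups, which gives the equatorial 3β-alcohol.

Step 8
Reactants: 11 hydroxy ketone
Product: 12 3β-hydroxy-9-methylidene-4,4,8α,10β-tetramethyl-trans-decalin
Conditions: Ph3PCH3Br, KOt-Bu, toluene, 90 °C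
Reagents that add atoms: methyltriphenylphosphonium bromide, C[P+](c1ccccc1)(c1ccccc1)c1ccccc1.[Br-]
Why: Wittig methylenation with the small non-stabilised ylide at elevated temperature is the standard answer to hindered, enolisable ketones; the 3-alkoxide is inert and C8 stays at its thermodynamic configuration.

Step 9
Reactants: 12 exocyclic alkene
Product: 13 9α,11-epoxide (spiro-oxirane; oxygen axial on the α face; C11 equatorial)
Conditions: mCPBA, NaHCO3, CH2Cl2, 0 °C
Reagents that add atoms: 3-chloroperoxybenzoic acid, OOC(=O)c1cccc(Cl)c1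
Why: Peracid (Prilezhaev) epoxidation of the only alkene takes place on the α face, anti to the adjacent axial 10β-methyl group, which puts the oxygen axial (9α) and C11 equatorial and so sets C9.

Step 10
Reactants: 13 spiro-epoxide
Product: 14 3β,9α-dihydroxy-9β-vinyl-4,4,8α,10β-tetramethyl-trans-decalin
Conditions: Me3SI, n-BuLi, THF, −10 → 23 °C
Reagents that add atoms: trimethylsulfonium iodide, C[S+](C)C.[I-]
Why: This is the one-carbon homologation of a terminal epoxide with dimethylsulfonium methylide: SN2 opening at the CH2 terminus C11 and ylide-induced β-elimination of Me2S give the vinyl carbinol, and the C9–O bond is never broken, so C9 is retained.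

Step 11
Reactants: 14 diol
Product: 15 3β-acetoxy-9α-hydroxy-9β-vinyl-4,4,8α,10β-tetramethyl-trans-decalin
Conditions: Ac2O, pyridine, DMAP (5 mol%), CH2Cl2, 23 °C
Reagents that add atoms: acetic anhydride, CC(=O)OC(C)=O
Why: DMAP-catalysed acylation distinguishes the secondary equatorial 3β-alcohol from the tertiary, doubly flanked 9α-alcohol, which stays free.

Step 12
Reactants: 15 vinyl carbinol acetate; 16 3-bromofuran-2(5H)-one
Product: 18 target 3β-acetoxy-9α-hydroxylabd-13-en-16,15-olide (CNP0117645.1), via B-alkyl-9-BBN borane 17 (not isolated)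
Conditions: 9-BBN-H, THF, 23 °C; then 16, PdCl2(dppf) (10 mol%), AsPh3, Cs2CO3, DMF/H2O, 23 → 40 °C
Reagents that add atoms: none
Why: Anti-Markovnikov hydroboration of the monosubstituted alkene places boron on C12, and the B-alkyl Suzuki–Miyaura coupling with the α-bromobutenolide forms C12–C13 under mild carbonate conditions that spare acetate, tertiary alcohol and lactone; no stereocentre is affected.

Compound list
1 | (R)-(−)-carvone | CC1=CC[C@H](CC1=O)C(C)=C | starting material
2 | (5R,6S)-6-methylcarvone (trans epimer shown) | C[C@H]1[C@@H](CC=C(C)C1=O)C(C)=C | intermediate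
3 | (5S,6R)-6-(hydroxymethyl)-6-methylcarvone | OC[C@@]1(C)[C@@H](CC=C(C)C1=O)C(C)=C | intermediate
4 | (1R,6S)-1,3-dimethyl-2-oxo-6-(prop-1-en-2-yl)cyclohex-3-ene-1-carbaldehyde | O=C[C@@]1(C)[C@@H](CC=C(C)C1=O)C(C)=C | intermediate
5 | (1R,6R)-6-(2-bromopropan-2-yl)-1,3-dimethyl-2-oxocyclohex-3-ene-1-carbaldehyde | O=C[C@@]1(C)[C@@H](CC=C(C)C1=O)C(C)(C)Br | intermediate
6 | diethylphosphonoacetic acid | OC(=O)CP(=O)(OCC)OCC | starting material
7 | β-keto phosphonate (5 with Br replaced by C(=O)CH2P(O)(OEt)2) | O=C[C@@]1(C)[C@@H](CC=C(C)C1=O)C(C)(C)C(=O)CP(=O)(OCC)OCC | intermediate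
8 | trans-octalin dienedione (Δ1,Δ7-3,9-dione; 5α-H; 10β-CH3) | O=C1C=C[C@@]2(C)[C@@H](CC=C(C)C2=O)C1(C)C | intermediate
9 | decalin-3,9-dione, C8 epimer mixture | O=C1CC[C@@]2(C)[C@@H](CCC(C)C2=O)C1(C)C | intermediate
10 | trans-decalin-3,9-dione, 8α-methyl | O=C1CC[C@@]2(C)[C@@H](CC[C@@H](C)C2=O)C1(C)C | intermediate
11 | 3β-hydroxy-9-ketone | O[C@H]1CC[C@@]2(C)[C@@H](CC[C@@H](C)C2=O)C1(C)C | intermediate
12 | 3β-hydroxy-9-methylidene decalin | O[C@H]1CC[C@@]2(C)[C@@H](CC[C@@H](C)C2=C)C1(C)C | intermediate
13 | 3β-hydroxy-9α,11-epoxide | O[C@H]1CC[C@@]2(C)[C@@H](CC[C@@H](C)[C@]23CO3)C1(C)C | intermediate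
14 | 3β,9α-diol with 9β-vinyl group | O[C@H]1CC[C@@]2(C)[C@@H](CC[C@@H](C)[C@]2(O)C=C)C1(C)C | intermediate
15 | 3β-acetate of 14 | CC(=O)O[C@H]1CC[C@@]2(C)[C@@H](CC[C@@H](C)[C@]2(O)C=C)C1(C)C | intermediate
16 | 3-bromofuran-2(5H)-one | O=C1OCC=C1Br | starting material
17 | C12 B-alkyl-9-BBN borane of 15 | CC(=O)O[C@H]1CC[C@@]2(C)[C@@H](CC[C@@H](C)[C@]2(O)CCB2C3CCCC2CCC3)C1(C)C | intermediate
18 | 3β-acetoxy-9α-hydroxylabd-13-en-16,15-olide (CNP0117645.1) | CC(=O)O[C@H]1CC[C@@]2(C)[C@@H](CC[C@@H](C)[C@]2(O)CCC2=CCOC2=O)C1(C)C | target

Total step count: 12. Longest linear sequence: 12 steps (1 → 18).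

Steps most likely to fail

Step 5. Several processes could spoil it:
- The tertiary bromide may lose HBr.
- The bromide may ionise and be captured by the aldehyde oxygen.
- Radical capture by the acylnickel species may be slow at the crowded C4.
- The linchpin may olefinate the aldehyde before it is acylated.

The fallback sets out from 4 and comes back at 8. Lithiated acetonitrile (LDA, MeCN, THF, −78 °C, cold AcOH quench) adds to the C1 aldehyde and gives the β-hydroxy nitrile F1. Iron-hydride hydrogen-atom transfer to the isopropenyl group (Fe(acac)3, PhSiH3, EtOH, 60 °C) then generates the C4 radical, which closes 6-exo-dig onto the nitrile carbon. Acidic work-up hydrolyses the imine to the 1-hydroxy-3-ketone F2, and dehydration (MsCl, Et3N, then DBU) returns 8.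

Step 8. Enolisation may outrun addition, and the ylide may attack too slowly at a carbonyl flanked by quaternary C10 and the C8 methine. The fallback sets out from 11 and comes back at 12. The smaller and more nucleophilic Me3SiCH2Li (CeCl3, THF, −78 → 0 °C) adds from the open α face and gives the β-hydroxysilane F3. Peterson elimination (KH, THF) then delivers 12; the configuration created at C9 is erased in that step.

Step 12. Transmetalation of the hindered, hydroxyl-bearing borane may be slow, and base may degrade the bromobutenolide. The fallback sets out from 15 and comes back at 18.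
- Borane 17 is formed as before and treated with I2/NaOMe, which gives the primary C12 iodide F4.
- The lithium enolate of 3-(phenylsulfanyl)oxolan-2-one (LDA, THF/HMPA, excess) is alkylated by it, giving the α-phenylsulfanyl lactone F5.
- mCPBA at −78 °C gives the sulfoxide F6.
- Thermal syn-elimination in toluene at 110 °C installs the C13=C14 double bond of 18.

Further compounds
F1 | step 5 | β-hydroxy nitrile from 4 and LiCH2CN (C1 epimers) | N#CCC(O)[C@@]1(C)[C@@H](CC=C(C)C1=O)C(C)=C
F2 | step 5 | 1-hydroxy-Δ7-octalin-3,9-dione (C1 epimers) | O=C1CC(O)[C@@]2(C)[C@@H](CC=C(C)C2=O)C1(C)C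
F3 | step 8 | 9β-hydroxy-9α-(trimethylsilylmethyl) adduct of 11 | O[C@H]1CC[C@@]2(C)[C@@H](CC[C@@H](C)[C@@]2(O)C[Si](C)(C)C)C1(C)C
F4 | step 12 | C12 primary iodide | CC(=O)O[C@H]1CC[C@@]2(C)[C@@H](CC[C@@H](C)[C@]2(O)CCI)C1(C)C
F5 | step 12 | α-phenylsulfanyl lactone (C13 epimers) | CC(=O)O[C@H]1CC[C@@]2(C)[C@@H](CC[C@@H](C)[C@]2(O)CCC2(Sc3ccccc3)CCOC2=O)C1(C)C
F6 | step 12 | α-phenylsulfinyl lactone (epimers) | CC(=O)O[C@H]1CC[C@@]2(C)[C@@H](CC[C@@H](C)[C@]2(O)CCC2(S(=O)c3ccccc3)CCOC2=O)C1(C)C
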